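## Retrosynthetic overview

1. Target ⇐ acylation of the C8 hydroxyl with the silyl-protected (R)-Roche acid, then one global desilylation.
2. Ten-membered ring (second ring, last C–C bond): C7–C8, closed by 10-exo addition of a samarium ketyl radical at C8 to C7 of a preformed 3-(acetoxymethyl)butenolide. Loss of acetate unveils the exo-methylene; C7 and C8 are set in this one step.
3. Butenolide (first ring): ring-closing metathesis of a 2-(acetoxymethyl)acrylate of the C6 bis-allylic alcohol; C6 comes from a catalytic asymmetric Ni/Cr alkenylation of crotonaldehyde.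
4. C4=C5 with C15: copper-catalysed anti-carbomagnesiation of propargyl alcohol (C3–C4 bond) and iodinolysis. C1=C10: 1,2-metalate rearrangement of lithiated 2,3-dihydrofuran, then Negishi coupling (C9–C10).
5. Building blocks: 2,3-dihydrofuran, MeLi, (1,3-dioxolan-2-ylmethyl)zinc bromide, propargyl alcohol, crotonaldehyde, 2-(bromomethyl)acrylic acid, (R)-Roche ester.

Assumption: atom labels follow germacrane numbering (C6 lactone O-carbon, C7 ring-fusion carbon, C8 acyloxy carbon, C12 lactone carbonyl, C13 exo-methylene, C14 ring methyl, C15 CH2OH carbon).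

## Route

Step 1
Reactants: 1 2,3-dihydrofuran
Product: 4 (3Z)-4-iodopent-3-en-1-ol, via 5-lithio-2,3-dihydrofuran 2 (not isolated), via dilithium alkenyl(methyl)cuprate 3 (not isolated)
Conditions: t-BuLi, THF–pentane, −78 → 0 °C; MeLi (2 equiv), CuI, Et2O–Me2S, −40 → 20 °C; I2, −78 → 0 °C; aq NH4Cl
Reagents that add atoms: methyllithium (C[Li]); iodine (II)
Why: Kocienski-type copper-mediated 1,2-metalate rearrangement of the α-lithiated enol ether: methyl migrates from copper to carbon with inversion as the ring C–O bond breaks, so methyl ends trans and copper (then iodine, with retention) cis to the hydroxyethyl chain, which is the Z geometry needed at C1=C10.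

Step 2
Reactants: 4 (3Z)-4-iodopent-3-en-1-ol; 5 (1,3-dioxolan-2-ylmethyl)zinc bromide
Product: 6 (3Z)-5-(1,3-dioxolan-2-yl)-4-methylpent-3-en-1-ol
Conditions: 5 (2.5 equiv), PdCl2(dppf) (5 mol%), THF, 50 °C
Reagents that add atoms: none
Why: Negishi sp2–sp3 cross-coupling, which retains the alkene geometry and tolerates the free hydroxyl; the wide-bite-angle ligand disfavours β-alkoxide elimination.

Step 3
Reactants: 6 (3Z)-5-(1,3-dioxolan-2-yl)-4-methylpent-3-en-1-ol
Product: 7 2-[(2Z)-5-bromo-2-methylpent-2-en-1-yl]-1,3-dioxolane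
Conditions: CBr4, PPh3, 2,6-lutidine, CH2Cl2, 0 °C
Reagents that add atoms: carbon tetrabromide (BrC(Br)(Br)Br)
Why: Appel bromination of the primary alcohol, buffered so the acetal survives; no alkene or stereocentre is touched.

Step 4
Reactants: 7 2-[(2Z)-5-bromo-2-methylpent-2-en-1-yl]-1,3-dioxolane; 8 prop-2-yn-1-ol
Product: 12 (2Z)-2-[(3Z)-5-(1,3-dioxolan-2-yl)-4-methylpent-3-en-1-yl]-3-iodoprop-2-en-1-ol, via Grignard reagent 9 (not isolated), via chloromagnesium propynolate 10 (not isolated), via cyclic alkenylmagnesium alkoxide 11 (not isolated)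
Conditions: 7, Mg, Et2O, 35 °C; 8 (1.3 equiv) + i-PrMgCl, Et2O, 0 °C; CuI (20 mol%), −10 → 20 °C, 16 h; I2, −40 → 0 °C; aq NH4Cl
Reagents that add atoms: iodine (II)
Why: Duboudin copper-catalysed anti-carbomagnesiation of the propargylic alkoxide puts the alkyl group on the internal carbon (C4) and magnesium on the terminal carbon, chelated cis to the alkoxymethyl group; iodinolysis with retention gives the (Z)-iodide, so C15 ends cis to the future C5–C6 bond.

Step 5
Reactants: 12 (2Z)-2-[(3Z)-5-(1,3-dioxolan-2-yl)-4-methylpent-3-en-1-yl]-3-iodoprop-2-en-1-ol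
Product: 13 tert-butyl({(2Z)-2-[(3Z)-5-(1,3-dioxolan-2-yl)-4-methylpent-3-en-1-yl]-3-iodoprop-2-en-1-yl}oxy)diphenylsilane
Conditions: TBDPSCl, imidazole, CH2Cl2, 0 → 25 °C
Reagents that add atoms: tert-butyl(chloro)diphenylsilane (CC(C)(C)[Si](Cl)(c1ccccc1)c1ccccc1)
Why: Standard silylation of the primary allylic alcohol; the acid-stable silyl group is chosen to survive the later acetal cleavage.

Step 6
Reactants: 13 tert-butyl({(2Z)-2-[(3Z)-5-(1,3-dioxolan-2-yl)-4-methylpent-3-en-1-yl]-3-iodoprop-2-en-1-yl}oxy)diphenylsilane; 14 (2E)-but-2-enal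
Product: 16 (2E,4S,5Z,9Z)-6-({[tert-butyl(diphenyl)silyl]oxy}methyl)-11-(1,3-dioxolan-2-yl)-10-methylundeca-2,5,9-trien-4-ol, via alkenylchromium dichloride 15 (not isolated)
Conditions: 14 (3 equiv), CrCl2 (15 mol%), Kishi oxazoline–sulfonamide ligand (17 mol%), Et3N, NiCl2·2,9-dimethyl-1,10-phenanthroline (2 mol%), Mn, Zr(C5H5)2Cl2, LiCl, MeCN, 25 °C
Reagents that add atoms: none
Why: Catalytic asymmetric Nozaki–Hiyama–Kishi alkenylation: zerovalent nickel activates the C–I bond with retention of alkene geometry and hands the alkenyl group to trivalent chromium bearing the chiral sulfonamide, which adds 1,2 to the enal and sets C6; the ligand antipode is chosen to give the 4S carbinol (to be confirmed by Mosher esters).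

Step 7
Reactants: 16 (2E,4S,5Z,9Z)-6-({[tert-butyl(diphenyl)silyl]oxy}methyl)-11-(1,3-dioxolan-2-yl)-10-methylundeca-2,5,9-trien-4-ol; 17 2-(bromomethyl)prop-2-enoic acid
Product: 19 (2E,4S,5Z,9Z)-6-({[tert-butyl(diphenyl)silyl]oxy}methyl)-11-(1,3-dioxolan-2-yl)-10-methylundeca-2,5,9-trien-4-yl 2-(acetoxymethyl)prop-2-enoate, via bromomethylacrylate ester 18 (not isolated)
Conditions: 17, DCC, DMAP (10 mol%), CH2Cl2, 0 °C; then Bu4NOAc, 25 °C
Reagents that add atoms: tetrabutylammonium acetate (CC(=O)[O-].CCCC[N+](CCCC)(CCCC)CCCC)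
Why: Steglich esterification leaves C6 untouched, and acetate then displaces the activated allylic bromide (direct and allylic displacement give the same product), which swaps a C–Br bond that SmI2 would reduce first for a leaving group it does not touch.

Step 8
Reactants: 19 (2E,4S,5Z,9Z)-6-({[tert-butyl(diphenyl)silyl]oxy}methyl)-11-(1,3-dioxolan-2-yl)-10-methylundeca-2,5,9-trien-4-yl 2-(acetoxymethyl)prop-2-enoate
Product: 20 [(5R)-5-[(1Z,5Z)-2-({[tert-butyl(diphenyl)silyl]oxy}methyl)-7-(1,3-dioxolan-2-yl)-6-methylhepta-1,5-dien-1-yl]-2-oxo-2,5-dihydrofuran-3-yl]methyl acetate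
Conditions: second-generation Grubbs catalyst (5 mol%), CH2Cl2 (5 mM), 40 °C
Reagents that add atoms: none
Why: Ring-closing metathesis forms the five-membered butenolide: the ruthenium carbene loads on the disubstituted propenyl group and closes onto the acrylate while both trisubstituted alkenes stay inert; C6 is unchanged (the descriptor becomes 5R only through priorities).

Step 9
Reactants: 20 [(5R)-5-[(1Z,5Z)-2-({[tert-butyl(diphenyl)silyl]oxy}methyl)-7-(1,3-dioxolan-2-yl)-6-methylhepta-1,5-dien-1-yl]-2-oxo-2,5-dihydrofuran-3-yl]methyl acetate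
Product: 21 [(5R)-5-[(1Z,5Z)-2-({[tert-butyl(diphenyl)silyl]oxy}methyl)-6-methyl-8-oxoocta-1,5-dien-1-yl]-2-oxo-2,5-dihydrofuran-3-yl]methyl acetate
Conditions: TESOTf, 2,4,6-collidine, CH2Cl2, 0 °C; then H2O
Reagents that add atoms: water (O)
Why: Fujioka–Kita acetal cleavage through a collidinium intermediate under weakly basic conditions, chosen so the β,γ-unsaturated aldehyde does not slip into conjugation and the silyl ether, acetate and C6 survive; 21 is used at once.

Step 10
Reactants: 21 [(5R)-5-[(1Z,5Z)-2-({[tert-butyl(diphenyl)silyl]oxy}methyl)-6-methyl-8-oxoocta-1,5-dien-1-yl]-2-oxo-2,5-dihydrofuran-3-yl]methyl acetate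
Product: 24 (3aR,4S,6Z,10Z,11aR)-10-({[tert-butyl(diphenyl)silyl]oxy}methyl)-4-hydroxy-6-methyl-3-methylidene-3a,4,5,8,9,11a-hexahydrocyclodeca[b]furan-2(3H)-one, via samarium ketyl 22 (not isolated), via samarium enolate 23 (not isolated)
Conditions: SmI2 (2.5 equiv), HMPA (10 equiv), THF, 2 mM (21 added over 6 h), −78 → −40 °C; aq NH4Cl at −78 °C
Reagents that add atoms: none
Why: Proposed new method: SmI2–HMPA reduces the aldehyde to a nucleophilic ketyl radical that adds 10-exo to the electron-poor β-carbon C7 of the butenolide on the face anti to the C6 alkenyl arm (trans lactone, 7R), through a staggered transition state with C9 anti to C11, H8 between C6 and C11 and the bulky samarium-bound oxygen in the open sector beside H7, where it can bridge to the lactone carbonyl (8S); the resulting α-lactone radical is reduced to a samarium enolate that expels acetate to give the exo-methylene; the closest known reactions are SmI2 ketyl additions to enoates and butenolides with β-elimination and the eight-membered ketyl–olefin cyclisations.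

Step 11
Reactants: 25 methyl (2R)-3-hydroxy-2-methylpropanoate
Product: 27 (2R)-3-{[tert-butyl(dimethyl)silyl]oxy}-2-methylpropanoic acid, via silyl ether methyl ester 26 (not isolated)
Conditions: TBSCl, imidazole, DMF, 25 °C; then LiOH, THF–H2O, 0 → 25 °C; 1 M HCl to pH 4
Reagents that add atoms: tert-butyl(chloro)dimethylsilane (CC(C)(C)[Si](C)(C)Cl); lithium hydroxide ([Li+].[OH-])
Why: Silylation followed by saponification in the same flask; the α-stereocentre comes from the chiral pool and is not epimerised under these mild conditions.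

Step 12
Reactants: 24 (3aR,4S,6Z,10Z,11aR)-10-({[tert-butyl(diphenyl)silyl]oxy}methyl)-4-hydroxy-6-methyl-3-methylidene-3a,4,5,8,9,11a-hexahydrocyclodeca[b]furan-2(3H)-one; 27 (2R)-3-{[tert-butyl(dimethyl)silyl]oxy}-2-methylpropanoic acid
Product: 28 (3aR,4S,6Z,10Z,11aR)-10-({[tert-butyl(diphenyl)silyl]oxy}methyl)-6-methyl-3-methylidene-2-oxo-2,3,3a,4,5,8,9,11a-octahydrocyclodeca[b]furan-4-yl (2R)-3-{[tert-butyl(dimethyl)silyl]oxy}-2-methylpropanoate
Conditions: EDC·HCl, DMAP (0.3 equiv), CH2Cl2, 0 → 25 °C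
Reagents that add atoms: none
Why: Carbodiimide (Steglich) esterification acylates the C8 hydroxyl with retention at C8 and without epimerising the acid; it is run cold and short to avoid lactone migration to O8.

Step 13
Reactants: 28 (3aR,4S,6Z,10Z,11aR)-10-({[tert-butyl(diphenyl)silyl]oxy}methyl)-6-methyl-3-methylidene-2-oxo-2,3,3a,4,5,8,9,11a-octahydrocyclodeca[b]furan-4-yl (2R)-3-{[tert-butyl(dimethyl)silyl]oxy}-2-methylpropanoate
Product: 29 (3aR,4S,6Z,10Z,11aR)-10-(hydroxymethyl)-6-methyl-3-methylidene-2-oxo-2,3,3a,4,5,8,9,11a-octahydrocyclodeca[b]furan-4-yl (2R)-3-hydroxy-2-methylpropanoate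
Conditions: HF·pyridine, pyridine, THF, 0 → 25 °C
Reagents that add atoms: none
Why: Buffered fluoride desilylation removes both silyl ethers and leaves the α-methylene lactone, the ester and all stereocentres untouched.

## Compound list

1 | 2,3-dihydrofuran | C1=COCC1 | starting material
2 | 5-lithio-2,3-dihydrofuran | [Li]C1=CCCO1 | intermediate
3 | dilithium methyl[(2Z)-5-oxidopent-2-en-2-yl]cuprate (monovalent copper) | [Li+].[Li+].C[Cu-]/C(C)=C\CC[O-] | intermediate
4 | (3Z)-4-iodopent-3-en-1-ol | I/C(C)=C\CCO | intermediate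
5 | (1,3-dioxolan-2-ylmethyl)zinc bromide | Br[Zn]CC1OCCO1 | starting material
6 | (3Z)-5-(1,3-dioxolan-2-yl)-4-methylpent-3-en-1-ol | OCC/C=C(/C)CC1OCCO1 | intermediate
7 | 2-[(2Z)-5-bromo-2-methylpent-2-en-1-yl]-1,3-dioxolane | BrCC/C=C(/C)CC1OCCO1 | intermediate
8 | prop-2-yn-1-ol | OCC#C | starting material
9 | [(3Z)-5-(1,3-dioxolan-2-yl)-4-methylpent-3-en-1-yl]magnesium bromide | Br[Mg]CC/C=C(/C)CC1OCCO1 | intermediate
10 | chloromagnesium prop-2-yn-1-olate | Cl[Mg]OCC#C | intermediate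
11 | 4-[(3Z)-5-(1,3-dioxolan-2-yl)-4-methylpent-3-en-1-yl]-2,5-dihydro-1,2-oxamagnesole (cyclic alkenylmagnesium alkoxide, Mg on C5 cis to the CH2O group) | [Mg]1OCC(CC/C=C(/C)CC2OCCO2)=C1 | intermediate
12 | (2Z)-2-[(3Z)-5-(1,3-dioxolan-2-yl)-4-methylpent-3-en-1-yl]-3-iodoprop-2-en-1-ol | OC/C(=C\I)CC/C=C(/C)CC1OCCO1 | intermediate
13 | tert-butyl({(2Z)-2-[(3Z)-5-(1,3-dioxolan-2-yl)-4-methylpent-3-en-1-yl]-3-iodoprop-2-en-1-yl}oxy)diphenylsilane | CC(C)(C)[Si](c1ccccc1)(c1ccccc1)OC/C(=C\I)CC/C=C(/C)CC1OCCO1 | intermediate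
14 | (2E)-but-2-enal | C/C=C/C=O | starting material
15 | alkenylchromium dichloride derived from 13 (trivalent chromium in place of iodine, same Z geometry) | CC(C)(C)[Si](c1ccccc1)(c1ccccc1)OC/C(=C\[Cr](Cl)Cl)CC/C=C(/C)CC1OCCO1 | intermediate
16 | (2E,4S,5Z,9Z)-6-({[tert-butyl(diphenyl)silyl]oxy}methyl)-11-(1,3-dioxolan-2-yl)-10-methylundeca-2,5,9-trien-4-ol | C/C=C/[C@H](O)/C=C(\CO[Si](c1ccccc1)(c1ccccc1)C(C)(C)C)CC/C=C(/C)CC1OCCO1 | intermediate
17 | 2-(bromomethyl)prop-2-enoic acid | OC(=O)C(=C)CBr | starting material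
18 | (2E,4S,5Z,9Z)-6-({[tert-butyl(diphenyl)silyl]oxy}methyl)-11-(1,3-dioxolan-2-yl)-10-methylundeca-2,5,9-trien-4-yl 2-(bromomethyl)prop-2-enoate | C=C(CBr)C(=O)O[C@@H](/C=C/C)/C=C(\CO[Si](c1ccccc1)(c1ccccc1)C(C)(C)C)CC/C=C(/C)CC1OCCO1 | intermediate
19 | (2E,4S,5Z,9Z)-6-({[tert-butyl(diphenyl)silyl]oxy}methyl)-11-(1,3-dioxolan-2-yl)-10-methylundeca-2,5,9-trien-4-yl 2-(acetoxymethyl)prop-2-enoate | CC(=O)OCC(=C)C(=O)O[C@@H](/C=C/C)/C=C(\CO[Si](c1ccccc1)(c1ccccc1)C(C)(C)C)CC/C=C(/C)CC1OCCO1 | intermediate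
20 | [(5R)-5-[(1Z,5Z)-2-({[tert-butyl(diphenyl)silyl]oxy}methyl)-7-(1,3-dioxolan-2-yl)-6-methylhepta-1,5-dien-1-yl]-2-oxo-2,5-dihydrofuran-3-yl]methyl acetate | CC(=O)OCC1=C[C@H](OC1=O)/C=C(\CO[Si](c1ccccc1)(c1ccccc1)C(C)(C)C)CC/C=C(/C)CC1OCCO1 | intermediate
21 | [(5R)-5-[(1Z,5Z)-2-({[tert-butyl(diphenyl)silyl]oxy}methyl)-6-methyl-8-oxoocta-1,5-dien-1-yl]-2-oxo-2,5-dihydrofuran-3-yl]methyl acetate | CC(=O)OCC1=C[C@H](OC1=O)/C=C(\CO[Si](c1ccccc1)(c1ccccc1)C(C)(C)C)CC/C=C(/C)CC=O | intermediate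
22 | samarium ketyl of 21 (carbon radical at C8, oxygen bound to diiodosamarium, trivalent samarium) | CC(=O)OCC1=C[C@H](OC1=O)/C=C(\CO[Si](c1ccccc1)(c1ccccc1)C(C)(C)C)CC/C=C(/C)C[CH]O[Sm](I)I | intermediate
23 | macrocyclic samarium lactone enolate with C8 samarium alkoxide, before loss of acetate (trivalent samarium) | CC(=O)OCC1=C(O[Sm](I)I)O[C@@H]2/C=C(\CO[Si](c3ccccc3)(c3ccccc3)C(C)(C)C)CC/C=C(/C)C[C@H](O[Sm](I)I)[C@@H]12 | intermediate
24 | (3aR,4S,6Z,10Z,11aR)-10-({[tert-butyl(diphenyl)silyl]oxy}methyl)-4-hydroxy-6-methyl-3-methylidene-3a,4,5,8,9,11a-hexahydrocyclodeca[b]furan-2(3H)-one | C=C1C(=O)O[C@@H]2/C=C(\CO[Si](c3ccccc3)(c3ccccc3)C(C)(C)C)CC/C=C(/C)C[C@H](O)[C@@H]12 | intermediate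
25 | methyl (2R)-3-hydroxy-2-methylpropanoate | COC(=O)[C@H](C)CO | starting material
26 | methyl (2R)-3-{[tert-butyl(dimethyl)silyl]oxy}-2-methylpropanoate | COC(=O)[C@H](C)CO[Si](C)(C)C(C)(C)C | intermediate
27 | (2R)-3-{[tert-butyl(dimethyl)silyl]oxy}-2-methylpropanoic acid | OC(=O)[C@H](C)CO[Si](C)(C)C(C)(C)C | intermediate
28 | (3aR,4S,6Z,10Z,11aR)-10-({[tert-butyl(diphenyl)silyl]oxy}methyl)-6-methyl-3-methylidene-2-oxo-2,3,3a,4,5,8,9,11a-octahydrocyclodeca[b]furan-4-yl (2R)-3-{[tert-butyl(dimethyl)silyl]oxy}-2-methylpropanoate | C=C1C(=O)O[C@@H]2/C=C(\CO[Si](c3ccccc3)(c3ccccc3)C(C)(C)C)CC/C=C(/C)C[C@H](OC(=O)[C@H](C)CO[Si](C)(C)C(C)(C)C)[C@@H]12 | intermediate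
29 | (3aR,4S,6Z,10Z,11aR)-10-(hydroxymethyl)-6-methyl-3-methylidene-2-oxo-2,3,3a,4,5,8,9,11a-octahydrocyclodeca[b]furan-4-yl (2R)-3-hydroxy-2-methylpropanoate (CNP0163821.5) | C=C1C(=O)O[C@@H]2/C=C(\CO)CC/C=C(/C)C[C@H](OC(=O)[C@H](C)CO)[C@@H]12 | target

## Step count and risks

Total step count: 13. Longest linear sequence: 12 (steps 1–10, 12, 13; step 11 is the side-chain branch).

**Step 10 (ring closure).** The ten-membered ketyl cyclisation has no direct precedent, the C8 configuration rests on a transition-state argument, and the aldehyde can instead be reduced or dimerise. The fallback sets out from 18 and comes back at 24, or at 28 if C8 comes out epimeric. It reverses the polarity of the closure. Bromide 18 is isolated instead of being treated with acetate and is closed by the same metathesis to the bromomethyl butenolide acetal F1. Acetal cleavage as in step 9 gives the bromo aldehyde F2. With CrCl2 in THF–DMF at 1 mM only the allylic C–Br bond is reduced, and the allyl species attacks the aldehyde through C7 (intramolecular Nozaki–Hiyama allylation), giving 24. If this or the main step gives mainly the C8-epimeric alcohol F3, Mitsunobu esterification of F3 with 27 (PPh3, DIAD) inverts C8 and rejoins the route at 28.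

**Step 6 (asymmetric alkenylation).** The enantioselectivity of the catalytic Ni/Cr coupling with a trisubstituted alkenyl iodide and crotonaldehyde is uncertain. The fallback sets out from 13 and comes back at 16. It replaces catalyst control by a resolution. Iodine–lithium exchange on 13 (t-BuLi, Et2O, −78 °C) gives the alkenyllithium F4, which adds to 14 to give the racemic carbinol F5. Sharpless kinetic resolution (Ti(OiPr)4, L-(+)-diisopropyl tartrate, t-BuOOH, 4 Å sieves, CH2Cl2, −20 °C, about 55% conversion) epoxidises the propenyl group of the (R)-enantiomer and leaves (S)-configured 16. The cis-substituted trisubstituted alkene is a poor substrate and should not interfere.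

**Step 12 (C8 acylation).** The C8 hydroxyl is hindered and sits 1,3 to the lactone carbonyl, so lactone migration to O8 can compete under DMAP. The fallback sets out from 21 and 27 and comes back at 28. It moves the acylation into the cyclisation flask. Acid 27 is converted into the acid chloride F6 (1-chloro-N,N,2-trimethylpropenylamine, CH2Cl2, 0 °C). The SmI2 cyclisation of 21 is run as in step 10, and instead of protonation the C8 samarium alkoxide is acylated by excess F6 (−78 → 0 °C), giving 28 without ever exposing the free hydroxy lactone to base.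

## Further compounds

F1 | step 10 | (5R)-3-(bromomethyl)-5-[(1Z,5Z)-2-({[tert-butyl(diphenyl)silyl]oxy}methyl)-7-(1,3-dioxolan-2-yl)-6-methylhepta-1,5-dien-1-yl]furan-2(5H)-one | BrCC1=C[C@H](OC1=O)/C=C(\CO[Si](c1ccccc1)(c1ccccc1)C(C)(C)C)CC/C=C(/C)CC1OCCO1
F2 | step 10 | (5R)-3-(bromomethyl)-5-[(1Z,5Z)-2-({[tert-butyl(diphenyl)silyl]oxy}methyl)-6-methyl-8-oxoocta-1,5-dien-1-yl]furan-2(5H)-one | BrCC1=C[C@H](OC1=O)/C=C(\CO[Si](c1ccccc1)(c1ccccc1)C(C)(C)C)CC/C=C(/C)CC=O
F3 | step 10 | (3aR,4R,6Z,10Z,11aR)-10-({[tert-butyl(diphenyl)silyl]oxy}methyl)-4-hydroxy-6-methyl-3-methylidene-3a,4,5,8,9,11a-hexahydrocyclodeca[b]furan-2(3H)-one (C8 epimer of 24) | C=C1C(=O)O[C@@H]2/C=C(\CO[Si](c3ccccc3)(c3ccccc3)C(C)(C)C)CC/C=C(/C)C[C@@H](O)[C@@H]12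
F4 | step 6 | alkenyllithium derived from 13 (lithium in place of iodine, same Z geometry) | CC(C)(C)[Si](c1ccccc1)(c1ccccc1)OC/C(=C\[Li])CC/C=C(/C)CC1OCCO1
F5 | step 6 | (2E,4RS,5Z,9Z)-6-({[tert-butyl(diphenyl)silyl]oxy}methyl)-11-(1,3-dioxolan-2-yl)-10-methylundeca-2,5,9-trien-4-ol (racemic 16) | C/C=C/C(O)/C=C(\CO[Si](c1ccccc1)(c1ccccc1)C(C)(C)C)CC/C=C(/C)CC1OCCO1
F6 | step 12 | (2R)-3-{[tert-butyl(dimethyl)silyl]oxy}-2-methylpropanoyl chloride | ClC(=O)[C@H](C)CO[Si](C)(C)C(C)(C)C
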